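**Retrosynthetic overview**

- Endgame: the target comes from fluoride desilylation, hydrogenolysis of a benzyl ester and a benzyl ether, and O-methylation of the C2 phenol of a ring-A salicylate.
- Feature the plan rests on: ring A is a benzoate (C1) with oxygen on both flanking carbons C2 and C6, the carbinol carbon on C3 and hydrogen on C4 and C5. C1–C2–C3 plus the carbinol is a δ-hydroxy-β-ketoester; C4–C5–C6(OAr) is a 3-aryloxypropynal that already carries ring B on oxygen.
- Key disconnections: C3–C4 (γ-aldol of the ketoester polyanion on the ynal aldehyde) and C1–C6 (6-endo-dig closure of the enol carbon on the oxygen-bearing alkyne carbon), then loss of the C4 oxygen. Ring A is the only ring formed; ring B is carried in as an arene.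
- Ketoester: asymmetric hydrogenation sets the (S)-carbinol and a crossed Claisen adds the acetate unit. Its δ-OH is left free so that the anion is an alkoxide-protected trianion that cannot β-eliminate, and a benzyl ester replaces a methyl ester to avoid a hindered saponification.
- Ynal: 4-methylsalicylaldehyde → benzyl ether → Baeyer–Villiger → ortho-formylation → dichlorovinyl ether (trichloroethylene) → reduction and silylation → lithium aryloxyacetylide → DMF.

Key step: step 10

Remark: the ring-A benzylic carbinol (para to the aryloxy group, ortho to methoxy) is treated as prone to acid ionisation, so every step after ring A exists is run under neutral or basic conditions. TBS = tert-butyldimethylsilyl.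

**Route**

Step 1
Reactants: 1 ethyl 5-methyl-3-oxohexanoate
Product: 2 ethyl (3S)-3-hydroxy-5-methylhexanoate
Conditions: H2 (10 atm), RuCl2[(S)-BINAP] (0.2 mol %), EtOH, 60 °C
Reagents that add atoms: none
Why: Noyori asymmetric hydrogenation of a β-ketoester, in which the ester-chelated ketone is reduced on one enantioface by the (S)-BINAP–Ru hydride; for alkyl β-ketoesters this should give the (3S)-alcohol, which is the stereocentre of the target.

Step 2
Reactants: 2 ethyl (3S)-3-hydroxy-5-methylhexanoate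
Product: 3 benzyl (5S)-5-hydroxy-7-methyl-3-oxooctanoate
Conditions: BnOAc (4 equiv), LDA (4 equiv), THF, −78 °C; then 2, −78 → −30 °C; AcOH quench at −78 °C
Reagents that add atoms: benzyl acetate, CC(=O)OCc1ccccc1
Why: Crossed Claisen condensation in which the first equivalent of ester enolate turns the hydroxyl into an alkoxide (so the β-oxygen cannot be eliminated and the stereocentre is untouched) and further enolate acylates on the ethyl ester, the product being held as its enolate until the quench.

Step 3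
Reactants: 4 2-hydroxy-4-methylbenzaldehyde
Product: 5 2-(benzyloxy)-4-methylbenzaldehyde
Conditions: BnBr, K2CO3, DMF, rt → 50 °C
Reagents that add atoms: benzyl bromide, BrCc1ccccc1
Why: Williamson etherification of the phenoxide, the only nucleophilic site present.

Step 4
Reactants: 5 2-(benzyloxy)-4-methylbenzaldehyde
Product: 7 2-(benzyloxy)-4-methylphenol, via 2-(benzyloxy)-4-methylphenyl formate 6 (not isolated)
Conditions: mCPBA, CH2Cl2, 0 °C → rt; NaHCO3 wash; K2CO3 (cat.), MeOH, rt
Reagents that add atoms: mCPBA, O=C(OO)c1cccc(Cl)c1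
Why: Baeyer–Villiger oxidation in which the electron-rich 2-alkoxyaryl group migrates in preference to hydride to give the aryl formate, which is cleaved by transesterification with methanol.

Step 5
Reactants: 7 2-(benzyloxy)-4-methylphenol
Product: 8 3-(benzyloxy)-2-hydroxy-5-methylbenzaldehyde
Conditions: MgCl2, Et3N, (CH2O)n, MeCN, reflux; 1 M HCl work-up
Reagents that add atoms: formaldehyde (as paraformaldehyde), C=O
Why: Magnesium-phenoxide-directed ortho-formylation (Casnati–Skattebøl) should deliver the formyl group to the only free position ortho to the hydroxyl, a second formaldehyde acting as hydride acceptor.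

Step 6
Reactants: 8 3-(benzyloxy)-2-hydroxy-5-methylbenzaldehyde
Product: 9 3-(benzyloxy)-2-{[(E)-1,2-dichloroethenyl]oxy}-5-methylbenzaldehyde
Conditions: Cl2C=CHCl (2 equiv), K2CO3, DMF, 70 °C (closed system, the dichloroacetylene formed is kept in solution)
Reagents that add atoms: trichloroethylene, ClC=C(Cl)Cl
Why: Known vinylation of phenols with trichloroethylene, in which base forms dichloroacetylene in situ, the phenoxide adds anti and protonation gives the (E)-1,2-dichlorovinyl ether; the linear electrophile tolerates the 2,6-disubstituted phenoxide, so the ring-B oxygen is joined to carbon without a hindered aryl–oxygen coupling.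

Step 7
Reactants: 9 3-(benzyloxy)-2-{[(E)-1,2-dichloroethenyl]oxy}-5-methylbenzaldehyde
Product: 10 {3-(benzyloxy)-2-{[(E)-1,2-dichloroethenyl]oxy}-5-methylphenyl}methanol
Conditions: NaBH4, MeOH/THF, 0 °C
Reagents that add atoms: none
Why: Borohydride reduction of the aryl aldehyde; the dichlorovinyl ether and the benzyl ether are inert to NaBH4.

Step 8
Reactants: 10 {3-(benzyloxy)-2-{[(E)-1,2-dichloroethenyl]oxy}-5-methylphenyl}methanol
Product: 11 tert-butyl({3-(benzyloxy)-2-{[(E)-1,2-dichloroethenyl]oxy}-5-methylphenyl}methoxy)dimethylsilane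
Conditions: TBSCl, imidazole, DMF, rt
Reagents that add atoms: tert-butyldimethylsilyl chloride, CC(C)(C)[Si](C)(C)Cl
Why: Standard silylation of a primary benzylic alcohol, giving a group that should survive n-BuLi, LDA and gold and leave with fluoride at the end.

Step 9
Reactants: 11 tert-butyl({3-(benzyloxy)-2-{[(E)-1,2-dichloroethenyl]oxy}-5-methylphenyl}methoxy)dimethylsilane
Product: 14 3-{2-(benzyloxy)-6-[(TBS-oxy)methyl]-4-methylphenoxy}prop-2-ynal, via aryl chloroethynyl ether 12 (not isolated), via lithium aryloxyacetylide 13 (not isolated)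
Conditions: n-BuLi (2.1 equiv), THF, −78 → −40 °C; DMF (3 equiv), −78 °C; inverse quench into cold aq. KH2PO4/MTBE; dried and used at once as a crude solution
Reagents that add atoms: N,N-dimethylformamide, CN(C)C=O
Why: Lithiation and β-elimination give the chloroalkyne, chlorine–lithium exchange gives the lithium aryloxyacetylide, and acetylide formylation with DMF gives a hemiaminal alkoxide that releases the ynal only in the buffered inverse quench, which keeps dimethylamine protonated and away from the push–pull ynal.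

Step 10
Reactants: 3 benzyl (5S)-5-hydroxy-7-methyl-3-oxooctanoate; 14 3-{2-(benzyloxy)-6-[(TBS-oxy)methyl]-4-methylphenoxy}prop-2-ynal
Product: 18 benzyl 6-{2-(benzyloxy)-6-[(TBS-oxy)methyl]-4-methylphenoxy}-2-hydroxy-3-[(1S)-1-(TBS-oxy)-3-methylbutyl]benzoate, via trilithium trianion 15 (not isolated), via tris-silyl aryloxy enyne 16 (not isolated), via silyloxy cyclohexenone 17 (not isolated)
Conditions: LDA (3.3 equiv), THF, −78 → −20 °C; 14, −78 °C; TBSOTf (3.6 equiv), −78 → 0 °C; pentane, filtration, evaporation; Ph3PAuNTf2 (5 mol %), i-PrOH (1.5 equiv), CH2Cl2, −20 °C → rt; DBU (2.5 equiv), rt; pH 5 buffer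
Reagents that add atoms: tert-butyldimethylsilyl triflate, CC(C)(C)[Si](C)(C)OS(=O)(=O)C(F)(F)F
Why: Proposed new method: the trianion 15 adds through its γ-carbon 1,2 to the aldehyde of 14 (C3–C4), the neighbouring alkoxide being a non-leaving group so that no E1cB loss of the carbinol oxygen can occur (Fráter–Seebach logic), and TBSOTf then caps both alkoxides and the enolate oxygen to give the 1-aryloxy-1,5-enyne 16, in which the propargylic oxygen cannot start a Meyer–Schuster shift and the ketoester can react only through carbon. Cationic gold(I) then polarises the ynol ether towards a ketenium-like species with its electrophilic end on the oxygen-bearing C6, and the silyl enol ether carbon C1 closes on it in a 6-endo-dig mode (C1–C6), i-PrOH taking the silyl group and protonating the vinyl-gold to give 17. DBU deprotonates the doubly activated C1–H and the enolate expels the C4 silanolate through the C5=C6 enol ether (vinylogous E1cB); tautomerisation then gives the aromatic ring A. The closest known reaction types are the γ-aldol of β-ketoester dianions, [3+3] salicylate syntheses from 1,3-bis(silyl enol ethers) and 1,3-dielectrophiles, and gold-catalysed 6-endo cycloisomerisation of 1-siloxy-1,5-enynes and carbocyclisation of silyl enol ethers onto alkynes. No new stereocentre remains (the C3 and C4 centres of 16 and 17 become sp2), and the (S)-carbinol is carried over unchanged because it is never ionised or eliminated, only the C4 oxygen being vinylogous to the C1 enolate. The step needs γ-carbon-to-aldehyde addition rather than conjugate addition (hard trianion at −78 °C, alkyne deactivated by the aryloxy donor) and C1-to-C6 closure rather than C1-to-C5 or O-cyclisation (secured by the ynol ether polarisation and the O-silylated enol).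

Step 11
Reactants: 18 benzyl 6-{2-(benzyloxy)-6-[(TBS-oxy)methyl]-4-methylphenoxy}-2-hydroxy-3-[(1S)-1-(TBS-oxy)-3-methylbutyl]benzoate
Product: 19 benzyl 6-{2-(benzyloxy)-6-[(TBS-oxy)methyl]-4-methylphenoxy}-2-methoxy-3-[(1S)-1-(TBS-oxy)-3-methylbutyl]benzoate
Conditions: MeI, Cs2CO3, DMF, rt → 40 °C
Reagents that add atoms: iodomethane, CI
Why: Williamson O-methylation; the caesium phenoxide breaks the hydrogen bond to the ester, and the benzyl ester and silyl ethers are inert to carbonate.

Step 12
Reactants: 19 benzyl 6-{2-(benzyloxy)-6-[(TBS-oxy)methyl]-4-methylphenoxy}-2-methoxy-3-[(1S)-1-(TBS-oxy)-3-methylbutyl]benzoate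
Product: 20 6-{2-hydroxy-6-[(TBS-oxy)methyl]-4-methylphenoxy}-2-methoxy-3-[(1S)-1-(TBS-oxy)-3-methylbutyl]benzoic acid
Conditions: H2 (1 atm), 10 % Pd/C, EtOAc, rt
Reagents that add atoms: none
Why: Hydrogenolysis of the benzyl ester and the aryl benzyl ether over palladium; the two benzylic C–O bonds of the skeleton are still bulky silyl ethers, which should resist C–O hydrogenolysis, and the diaryl ether is inert.

Step 13
Reactants: 20 6-{2-hydroxy-6-[(TBS-oxy)methyl]-4-methylphenoxy}-2-methoxy-3-[(1S)-1-(TBS-oxy)-3-methylbutyl]benzoic acid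
Product: 21 6-[2-hydroxy-6-(hydroxymethyl)-4-methylphenoxy]-3-[(1S)-1-hydroxy-3-methylbutyl]-2-methoxybenzoic acid (CNP0221397.1)
Conditions: TBAF (6 equiv), THF, 0 °C → rt; cold 0.5 M HCl to pH 3–4, EtOAc
Reagents that add atoms: none
Why: Fluoride-induced cleavage of both silyl ethers under non-acidic conditions, so the benzylic carbinol is not ionised and the (S) configuration is kept.

**Compound list**

1 | ethyl 5-methyl-3-oxohexanoate | CCOC(=O)CC(=O)CC(C)C | starting material
2 | ethyl (3S)-3-hydroxy-5-methylhexanoate | CCOC(=O)C[C@@H](O)CC(C)C | intermediate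
3 | benzyl (5S)-5-hydroxy-7-methyl-3-oxooctanoate | O=C(OCc1ccccc1)CC(=O)C[C@@H](O)CC(C)C | intermediate
4 | 2-hydroxy-4-methylbenzaldehyde | Cc1ccc(C=O)c(O)c1 | starting material
5 | 2-(benzyloxy)-4-methylbenzaldehyde | Cc1ccc(C=O)c(OCc2ccccc2)c1 | intermediate
6 | 2-(benzyloxy)-4-methylphenyl formate | Cc1ccc(OC=O)c(OCc2ccccc2)c1 | intermediate (not isolated)
7 | 2-(benzyloxy)-4-methylphenol | Cc1ccc(O)c(OCc2ccccc2)c1 | intermediate
8 | 3-(benzyloxy)-2-hydroxy-5-methylbenzaldehyde | O=Cc1cc(C)cc(OCc2ccccc2)c1O | intermediate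
9 | 3-(benzyloxy)-2-{[(E)-1,2-dichloroethenyl]oxy}-5-methylbenzaldehyde | O=Cc1cc(C)cc(OCc2ccccc2)c1O/C(Cl)=C\Cl | intermediate
10 | {3-(benzyloxy)-2-{[(E)-1,2-dichloroethenyl]oxy}-5-methylphenyl}methanol | OCc1cc(C)cc(OCc2ccccc2)c1O/C(Cl)=C\Cl | intermediate
11 | tert-butyl({3-(benzyloxy)-2-{[(E)-1,2-dichloroethenyl]oxy}-5-methylphenyl}methoxy)dimethylsilane | CC(C)(C)[Si](C)(C)OCc1cc(C)cc(OCc2ccccc2)c1O/C(Cl)=C\Cl | intermediate
12 | tert-butyl({3-(benzyloxy)-2-[(chloroethynyl)oxy]-5-methylphenyl}methoxy)dimethylsilane | CC(C)(C)[Si](C)(C)OCc1cc(C)cc(OCc2ccccc2)c1OC#CCl | intermediate (not isolated)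
13 | lithium 2-{2-(benzyloxy)-6-[(TBS-oxy)methyl]-4-methylphenoxy}ethynide | [Li+].[C-]#COc1c(OCc2ccccc2)cc(C)cc1CO[Si](C)(C)C(C)(C)C | intermediate (not isolated)
14 | 3-{2-(benzyloxy)-6-[(TBS-oxy)methyl]-4-methylphenoxy}prop-2-ynal | O=CC#COc1c(OCc2ccccc2)cc(C)cc1CO[Si](C)(C)C(C)(C)C | intermediate
15 | trilithium trianion of 3 (C2/C4 enolate–carbanion, C5 alkoxide) | [Li+].[Li+].[Li+].O=C(OCc1ccccc1)[CH-]C(=O)[CH-][C@@H]([O-])CC(C)C | intermediate (not isolated)
16 | benzyl 7-{2-(benzyloxy)-6-[(TBS-oxy)methyl]-4-methylphenoxy}-3,5-bis(TBS-oxy)-4-[(1S)-1-(TBS-oxy)-3-methylbutyl]hept-2-en-6-ynoate (mixture at C4 and C5) | O=C(OCc1ccccc1)C=C(O[Si](C)(C)C(C)(C)C)C([C@@H](O[Si](C)(C)C(C)(C)C)CC(C)C)C(O[Si](C)(C)C(C)(C)C)C#COc1c(OCc2ccccc2)cc(C)cc1CO[Si](C)(C)C(C)(C)C | intermediate (not isolated)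
17 | benzyl 2-{2-(benzyloxy)-6-[(TBS-oxy)methyl]-4-methylphenoxy}-4-(TBS-oxy)-6-oxo-5-[(1S)-1-(TBS-oxy)-3-methylbutyl]cyclohex-2-ene-1-carboxylate (mixture at the ring centres) | O=C(OCc1ccccc1)C1C(=O)C([C@@H](O[Si](C)(C)C(C)(C)C)CC(C)C)C(O[Si](C)(C)C(C)(C)C)C=C1Oc1c(OCc2ccccc2)cc(C)cc1CO[Si](C)(C)C(C)(C)C | intermediate (not isolated)
18 | benzyl 6-{2-(benzyloxy)-6-[(TBS-oxy)methyl]-4-methylphenoxy}-2-hydroxy-3-[(1S)-1-(TBS-oxy)-3-methylbutyl]benzoate | O=C(OCc1ccccc1)c1c(O)c([C@@H](O[Si](C)(C)C(C)(C)C)CC(C)C)ccc1Oc1c(OCc2ccccc2)cc(C)cc1CO[Si](C)(C)C(C)(C)C | intermediate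
19 | benzyl 6-{2-(benzyloxy)-6-[(TBS-oxy)methyl]-4-methylphenoxy}-2-methoxy-3-[(1S)-1-(TBS-oxy)-3-methylbutyl]benzoate | O=C(OCc1ccccc1)c1c(OC)c([C@@H](O[Si](C)(C)C(C)(C)C)CC(C)C)ccc1Oc1c(OCc2ccccc2)cc(C)cc1CO[Si](C)(C)C(C)(C)C | intermediate
20 | 6-{2-hydroxy-6-[(TBS-oxy)methyl]-4-methylphenoxy}-2-methoxy-3-[(1S)-1-(TBS-oxy)-3-methylbutyl]benzoic acid | OC(=O)c1c(OC)c([C@@H](O[Si](C)(C)C(C)(C)C)CC(C)C)ccc1Oc1c(O)cc(C)cc1CO[Si](C)(C)C(C)(C)C | intermediate
21 | 6-[2-hydroxy-6-(hydroxymethyl)-4-methylphenoxy]-3-[(1S)-1-hydroxy-3-methylbutyl]-2-methoxybenzoic acid | COc1c([C@@H](O)CC(C)C)ccc(Oc2c(O)cc(C)cc2CO)c1C(=O)O | target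

**Step count**

Total: 13 steps. Longest linear sequence: 11 steps (steps 3–13, from 2-hydroxy-4-methylbenzaldehyde).

**Steps most likely to fail**

1. Step 10 (key step, new method). What may go wrong:
   - incomplete γ-deprotonation of the alkoxide-bearing ketoester;
   - conjugate addition to the ynal with displacement of the aryloxide instead of 1,2-addition;
   - capture of the gold-activated ynol ether by i-PrOH or by the ortho oxygens of ring B instead of by C1;
   - elimination of the exocyclic silyloxy group during aromatisation.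

   Fallback by known chemistry, from 8 back to 19 (steps 10 and 11 bypassed), in which the diaryl ether is made by Ullmann coupling on a preformed ring A. Compound 8 would be reduced (NaBH4) to 2-(benzyloxy)-6-(hydroxymethyl)-4-methylphenol F1 and silylated at the primary hydroxyl (TBSCl, imidazole, 0 °C) to 2-(benzyloxy)-6-[(TBS-oxy)methyl]-4-methylphenol F2. Purchased 4-bromo-2-methoxybenzaldehyde would be treated with i-BuMgBr to give racemic 1-(4-bromo-2-methoxyphenyl)-3-methylbutan-1-ol F3, which is oxidised (Dess–Martin periodinane) to 1-(4-bromo-2-methoxyphenyl)-3-methylbutan-1-one F4. Corey–Bakshi–Shibata reduction with the (R)-oxazaborolidine and BH3·SMe2 should give (1S)-1-(4-bromo-2-methoxyphenyl)-3-methylbutan-1-ol F5, which is silylated to its TBS ether F6. Deprotonation between OMe and Br (LDA, THF, −78 °C) and trapping with benzyl chloroformate would give benzyl 6-bromo-2-methoxy-3-[(1S)-1-(TBS-oxy)-3-methylbutyl]benzoate F7. Ullmann ether coupling of F7 with F2 (CuI, picolinic acid, K3PO4, DMSO, 90 °C) would then give 19.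

2. Step 9. What may go wrong: addition of dimethylamine or water to the push–pull ynal during the quench, or loss of the ynal on concentration. Fallback from 11 back to 14, avoiding any amine by-product: the acetylide 13 is generated as before and trapped with monomeric formaldehyde (from paraformaldehyde) to give 3-{2-(benzyloxy)-6-[(TBS-oxy)methyl]-4-methylphenoxy}prop-2-yn-1-ol F8. This is oxidised under neutral conditions (MnO2, CH2Cl2, or Dess–Martin periodinane with NaHCO3) and the solution of 14 is used directly.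

3. Step 2. What may go wrong: self-condensation of the benzyl acetate enolate outrunning acylation by the alkoxide-bearing ester, or lactonisation of the product on work-up. Fallback from 2 back to 3 by acyl-imidazolide homologation. Compound 2 is silylated (TBSCl, imidazole) to ethyl (3S)-3-(TBS-oxy)-5-methylhexanoate F9 and saponified (LiOH, THF/H2O) to (3S)-3-(TBS-oxy)-5-methylhexanoic acid F10. CDI converts F10 into the acyl imidazolide (3S)-3-(TBS-oxy)-1-(imidazol-1-yl)-5-methylhexan-1-one F11. Condensation of F11 with magnesium mono-benzyl malonate (Masamune–Brooks) gives benzyl (5S)-5-(TBS-oxy)-7-methyl-3-oxooctanoate F12, whose silyl group is removed with HF·pyridine in THF to give 3.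

**Further compounds**

F1 | step 10 | 2-(benzyloxy)-6-(hydroxymethyl)-4-methylphenol | OCc1cc(C)cc(OCc2ccccc2)c1O
F2 | step 10 | 2-(benzyloxy)-6-[(TBS-oxy)methyl]-4-methylphenol | CC(C)(C)[Si](C)(C)OCc1cc(C)cc(OCc2ccccc2)c1O
F3 | step 10 | rac-1-(4-bromo-2-methoxyphenyl)-3-methylbutan-1-ol | COc1cc(Br)ccc1C(O)CC(C)C
F4 | step 10 | 1-(4-bromo-2-methoxyphenyl)-3-methylbutan-1-one | COc1cc(Br)ccc1C(=O)CC(C)C
F5 | step 10 | (1S)-1-(4-bromo-2-methoxyphenyl)-3-methylbutan-1-ol | COc1cc(Br)ccc1[C@@H](O)CC(C)C
F6 | step 10 | [(1S)-1-(4-bromo-2-methoxyphenyl)-3-methylbutoxy](tert-butyl)dimethylsilane | COc1cc(Br)ccc1[C@@H](O[Si](C)(C)C(C)(C)C)CC(C)C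
F7 | step 10 | benzyl 6-bromo-2-methoxy-3-[(1S)-1-(TBS-oxy)-3-methylbutyl]benzoate | O=C(OCc1ccccc1)c1c(OC)c([C@@H](O[Si](C)(C)C(C)(C)C)CC(C)C)ccc1Br
F8 | step 9 | 3-{2-(benzyloxy)-6-[(TBS-oxy)methyl]-4-methylphenoxy}prop-2-yn-1-ol | OCC#COc1c(OCc2ccccc2)cc(C)cc1CO[Si](C)(C)C(C)(C)C
F9 | step 2 | ethyl (3S)-3-(TBS-oxy)-5-methylhexanoate | CCOC(=O)C[C@@H](O[Si](C)(C)C(C)(C)C)CC(C)C
F10 | step 2 | (3S)-3-(TBS-oxy)-5-methylhexanoic acid | OC(=O)C[C@@H](O[Si](C)(C)C(C)(C)C)CC(C)C
F11 | step 2 | (3S)-3-(TBS-oxy)-1-(imidazol-1-yl)-5-methylhexan-1-one | O=C(C[C@@H](O[Si](C)(C)C(C)(C)C)CC(C)C)n1ccnc1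
F12 | step 2 | benzyl (5S)-5-(TBS-oxy)-7-methyl-3-oxooctanoate | O=C(OCc1ccccc1)CC(=O)C[C@@H](O[Si](C)(C)C(C)(C)C)CC(C)C
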